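(All runs are calculated with made-up constants; the scatter is artificial.)

In a closed flask where one step takes one substrate and one partner, the difference Δ = c_partner − c_substrate doesn't change, whatever the rate does. Substrate is the limiting reagent in each recipe below, and its balance is c_substrate = charge − target made, with any target charged at the start left out of the count.

| setting | red | violet | teal | blue | green |
|---|---|---|---|---|---|
| substrate | 100 mM | 40.0 mM | 100 mM | 100 mM | 33.0 mM |
| partner | 250 mM | 190 mM | 250 mM | 500 mM | 250 mM |
| catalyst | 10.0 mM | 10.0 mM | 10.0 mM | 10.0 mM | 20.0 mM |
| target |  |  | 50.0 mM |  |  |
| time |  |  |  |  | 7.0 min |

| red run: time / min | red run: [target] / mM | violet run: time / min | violet run: [target] / mM | teal run: time / min | teal run: [target] / mM | blue run: time / min | blue run: [target] / mM |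
|---|---|---|---|---|---|---|---|
| 0.28 | 2.2 | 0.28 | 0.6 | 0.28 | 49.1 | 0.28 | 1.0 |
| 0.63 | 0 | 0.63 | 0 | 0.63 | 51.1 | 0.63 | 3.3 |
| 1.4 | 6.1 | 1.4 | 0 | 1.4 | 55.3 | 1.4 | 11.4 |
| 3.1 | 22.0 | 3.1 | 6.8 | 3.1 | 75.2 | 3.1 | 42.5 |
| 7.0 | 58.4 | 7.0 | 20.3 | 7.0 | 109.8 | 7.0 | 87.3 |

(standard deviation of a reading: 2 mM)

- how the opening rate goes with [substrate] round the charge of the red run: the exponent of the rate at two percent of substrate gone to target (one fixed amount of target, the same in the runs compared)
- how the opening rate goes with [partner] round the charge of the red run: the exponent of the rate at two percent of substrate gone to target
- the violet run starts with 60.0 mM less of substrate and of partner than the red run, and with no target. Compared where both hold the same amount of substrate, once fifteen percent of what the violet run was charged with has turned into target, is the violet run faster, slower or alike (within a tenth)?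
- target in the green run at 7.0 min, as a share of the substrate charged

- Overall: substrate + partner -> target, with catalyst as catalyst.
- Constant volume, constant temperature.
- "The second partner" is partner.
- An order is taken over about fifteen percent of the charge, up and down.

The decision is whether the green run can be charged as written and stopped at 7.0 min. It has twice the catalyst of the red run, and no earlier run changes catalyst. If the rate is first order in substrate, in partner and in catalyst, the invariant lets me integrate the balance exactly:

clock = ln[ (c_partner / c_partner at start) · (c_substrate at start / c_substrate) ] / (Δ · c_catalyst)

The charges cancel in this quantity, so runs that read alike at one time support the assumption. At 7.0 min the red run gives 407 L² mol⁻², the violet run 397 L² mol⁻², the teal run 425 L² mol⁻² and the blue run 468 L² mol⁻². Their mean, 424 L² mol⁻², is the clock: the charge-free progress of the flask per unit of catalyst at that time.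

The same mean at 3.1 min is 111 L² mol⁻². The clock therefore grows 3.82 times while time grows 2.26 times, and it runs faster late than early. Three answers follow.

Growth as a power of time has the exponent

n = 1.65

At a fixed small amount of target, a richer charge arrives earlier on this clock, so the opening orders in substrate and in partner are both about 1/n, or 0.606. That is a rough figure, read later than the opening.

The violet and red runs share the same Δ, 0.150 M, so at equal substrate they hold equal partner and can differ only in clock speed. The red run has read 58.4 mM at 7.0 min, below the 60.0 mM it has to make before it comes down to the violet charge. The violet run reads 6.8 mM at 3.1 min, close to the matched point. So the red run stands there later, when the clock runs faster, and I expect the violet run to be slower.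

For the green run I assume first order in catalyst, and the clock at 7.0 min then gives

ln[…] = clock · 20.0 mM · 0.217 M = 1.84

share = 85.9%

So I charge the green run as written and stop it at 7.0 min.

The forecast has orders of 0.55 (0.4 to 0.8) and 0.53 (0.4 to 0.8), says slower, and gives 84% (72% to 93%), a little below my share, with the words “I assume first order in catalyst, which no run tests”.

The flask gives orders of 0.56 and 0.55, the violet run slower, and 86.7% in the green run.

    active catalyst + substrate + partner → target + active catalyst (97.20 L² mol⁻² min⁻¹)
    catalyst → active catalyst (0.3696 min⁻¹)

Put through the same balance, the green share reads a clock of 437 L² mol⁻², beside 424 L² mol⁻² from the 4 earlier runs. The clock lags behind time through the slowness of the conversion of catalyst into active catalyst, which holds the green run at 86.7% against 95.4% without that slowness. The violet run shows the same lag at the matched point, where its rate stands at 0.64 of the red run's, against 1.0 without the slowness.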